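In the first hours of the cedar, maple and ash runs the target climbs as starting material falls, and two colleagues dispute what comes next. Reagent charged to the second phase crosses into the reaction phase, where it joins starting material reversibly to give target or pairs off to self-condensation product.

| flask | starting material | reagent in the second phase | remark | time | volume of the second phase over the first |
|---|---|---|---|---|---|
| cedar | 0.020 M | 0.018 M | run made earlier |  |  |
| maple | 0.020 M | 0.027 M | run made earlier |  |  |
| ash | 0.040 M | 0.036 M | run made earlier |  |  |
| flask | 0.020 M | 0.0360 M |  | 15 h | 1.0 |

- cedar (time / h: target / %, starting material / %): 0.667: 1.1, 101.3; 1.00: 1.1, 98.7; 1.50: 2.1, 97.4; 2.50: 4.5, 95.8; 4.00: 6.3, 91.1; 6.00: 8.7, 90.6; 10.0: 12.1, 87.8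
- maple (time / h: target / %, starting material / %): 1.33: 4.3, 98.0; 2.50: 5.9, 93.0; 4.00: 10.5, 91.0; 5.00: 12.4, 88.0; 6.00: 12.3, 87.8; 8.00: 13.0, 86.3; 10.0: 12.7, 87.6
- ash (time / h: target / %, starting material / %): 0.833: 1.5, 96.3; 2.50: 7.6, 93.5; 4.00: 10.1, 91.4; 6.00: 14.4, 88.2; 10.0: 17.2, 82.4

(readings scatter by 1 percentage point)

- in the second phase: reagent in the second phase; everything else is in the first
- charges count per volume of the first phase; a concentration in a rate is the amount of a species over the volume of its own phase; every rate counts per litre of the first phase
- steps under discussion: 2 reagent in the reaction phase -> self-condensation product; reagent in the reaction phase <-> reagent in the second phase; starting material + reagent in the reaction phase <-> target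
- the earlier runs hold the two phases in the same ratio of volumes as the flask asked about

- amount of target at 15 h, in percent of the starting material charged
- the change that raises the amount of target at 15 h, in percent of the starting material charged most ("none" if none brings more than 2 percentage points) (gamma / zeta / none)
- amount of target at 15 h, in percent of the starting material charged, after zeta

- gamma: doubling the amount of reagent in the second phase, all else as stated
- zeta: doubling the transfer coefficient of the reagent in the second phase, all else as stated

The first colleague expects a steady climb under kinetic control. The ash run has the flask's reagent charge, and shares of starting material need not depend on its charge, so she extends ash's slope from 6.00 h to 10.0 h up to 15 h and gets 20.7 %.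

The second colleague, whose reckoning I share, expects thermodynamic control. Divide the forward rate of the target step by its back rate and time drops out: at a standstill, the target share over the starting-material share follows the reaction-phase reagent level. Maple seems to stand still from 6.00 h on. Assuming that level goes in proportion to the charge, those readings give a quotient per reagent charge of 5.38 M⁻¹. The flask's charge then gives a quotient of 0.194, so 16.2 % target. Doubling the charge takes that quotient to 0.387, so 27.9 % target under gamma. The quotient read from maple gives me no number for zeta.

The forecast gives 16.5 %, names gamma as the best change, and gives 17.5 % after zeta, on the grounds that “The limit therefore tracks the reaction-phase reagent level”. It takes that level as the square root of the feed, whereas I take it as proportional to the charge.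

The simulation gives 17.2 %, with gamma best at a gain of 7.1 percentage points, and 16.9 % after zeta. The flask's target is 17.1 % at 7.50 h and 17.2 % at 15.0 h, so the plateau view holds and the climb stays below the first colleague's number. Her view fits the early hours, with 4.81 % at 1.50 h and the target still rising.

    2 reagent in the reaction phase → self-condensation product (k = 2.80 M⁻¹ h⁻¹)
    reagent in the reaction phase ⇌ reagent in the second phase, rate k2*([reagent in the reaction phase] - [reagent in the second phase]/K2) per volume of the first phase (partition coefficient = 0.520, kL = 0.0670 h⁻¹)
    starting material + reagent in the reaction phase ⇌ target (K = 17.0 M⁻¹, k = 21.0 M⁻¹ h⁻¹)

The flask's result gives a quotient per charge of 5.76 M⁻¹, against the 5.38 M⁻¹ read from maple. The neighbouring flask has 0.050 M of starting material and the same reagent charge, so the same reckoning again gives 16.2 % target. That flask holds 15.8 % target beside 84 % starting material at 15.0 h, a quotient per charge of 5.23 M⁻¹.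

(The numbers in the tables are calculated with made-up constants; noise was put on by code.)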